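**Plan**

- Retrosynthetic cuts, in order: the six O–benzyl bonds; on the central ring, the aryl–C(=O) bond to the 2-methylbutanoyl group together with the neighbouring aryl C–O bond (both made at once from an aryne and the chiral acid); the two CH2–aryl bonds to the outer rings; the aryl–Si/aryl–OTf pair back to an ortho-bromophenol; the aryl–butanoyl bond of each outer ring.
- Enabling feature: on the central ring the acyl-bearing carbon and one C–OH carbon are direct neighbours. The first is flanked by a second oxygen-bearing carbon and the second by a CH2–aryl carbon, so an aryne across these two atoms is polarised to take oxygen next to the arm and carbon next to the oxygen.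
- Forward order: all three benzene rings are bought and no ring is built. The outer ring (steps 1–3) and the central silyl triflate diol (steps 4–8) are made separately, with silicon installed by organolithium chemistry before any ketone is present. A twofold Friedel–Crafts benzylation joins the three rings (step 9), the aryne step adds the last side chain (step 10) and hydrogenolysis finishes (step 11).
- Stereochemistry: the single stereocentre is bought as (S)-2-methylbutanoic acid and enters in step 10, where its alpha carbon takes no part in bond formation.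

Key step: step 10

Remark: 2,4,6-trihydroxybenzaldehyde, the commercial formyl derivative of phloroglucinol, is taken as the source of the central ring.

**Route**

Step 1
Reactants: 1 2-methylbenzene-1,3,5-triol (2-methylphloroglucinol); 2 butanoyl chloride
Product: 3 1-(2,4,6-trihydroxy-3-methylphenyl)butan-1-one
Conditions: AlCl3 (3.5 equiv), CH2Cl2–PhNO2, 0 °C to 45 °C; ice/aq. HCl
Reagents that add atoms: none
Why: Friedel–Crafts acylation of the strongly activated triol at one of its two equivalent free ring carbons is the standard entry to acylphloroglucinols, and the chelated ketone that forms deactivates the ring against a second acylation.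

Step 2
Reactants: 3 1-(2,4,6-trihydroxy-3-methylphenyl)butan-1-one
Product: 4 1-[4,6-bis(benzyloxy)-2-hydroxy-3-methylphenyl]butan-1-one
Conditions: BnBr (2.1 equiv), K2CO3 (2.2 equiv), acetone, reflux
Reagents that add atoms: benzyl bromide, BrCc1ccccc1
Why: Williamson etherification under carbonate should take the para hydroxyl and the ortho hydroxyl that has a ring CH as neighbour, because the third hydroxyl is tied to the ketone by a hydrogen bond and buttressed by the ring methyl group, as is usual in partial alkylation of C-methylated phloroacylphenones.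

Step 3
Reactants: 4 1-[4,6-bis(benzyloxy)-2-hydroxy-3-methylphenyl]butan-1-one
Product: 5 1-[4,6-bis(benzyloxy)-2-methoxy-3-methylphenyl]butan-1-one
Conditions: MeI (5 equiv), K2CO3 (3 equiv), DMF, 50 °C
Reagents that add atoms: iodomethane, CI
Why: Williamson methylation of the remaining chelated phenol with excess iodomethane in DMF puts the methoxy group between the butanoyl and methyl substituents and leaves the ring CH between the two benzyloxy groups as the only nucleophilic site for step 9.

Step 4
Reactants: 6 2,4,6-trihydroxybenzaldehyde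
Product: 7 2,4-bis(benzyloxy)-6-hydroxybenzaldehyde
Conditions: BnBr (2.05 equiv), K2CO3 (2.2 equiv), DMF, 0 °C to rt
Reagents that add atoms: benzyl bromide, BrCc1ccccc1
Why: Partial Williamson benzylation of this aldehyde is a known selective reaction in which the hydroxyl chelated to the formyl group stays free, and this free oxygen is thereby singled out as the later triflate oxygen.

Step 5
Reactants: 7 2,4-bis(benzyloxy)-6-hydroxybenzaldehyde
Product: 8 4,6-bis(benzyloxy)-3-bromo-2-hydroxybenzaldehyde
Conditions: NBS (1.0 equiv), MeCN, 0 °C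
Reagents that add atoms: N-bromosuccinimide, O=C1CCC(=O)N1Br
Why: Electrophilic aromatic bromination of a chelated 2-hydroxy-4,6-dialkoxybenzaldehyde goes ortho to the free phenol, between OH and OBn, since the other ring CH is shielded by two benzyloxy groups, and one equivalent of NBS at 0 °C should stop at the monobromide.

Step 6
Reactants: 8 4,6-bis(benzyloxy)-3-bromo-2-hydroxybenzaldehyde
Product: 9 2,4-bis(benzyloxy)-5-bromo-6-hydroxybenzene-1,3-dicarbaldehyde
Conditions: POCl3 (3 equiv), DMF, 0 °C to 70 °C; then H2O, 50 °C
Reagents that add atoms: N,N-dimethylformamide, CN(C)C=O; water, O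
Why: Vilsmeier–Haack formylation has a single ring position left, and this carbon is para to the free hydroxyl and ortho to both benzyloxy groups but only meta to the formyl group and bromine, so it should keep enough phloroglucinol-like nucleophilicity for the chloroiminium ion.

Step 7
Reactants: 9 2,4-bis(benzyloxy)-5-bromo-6-hydroxybenzene-1,3-dicarbaldehyde
Product: 10 3,5-bis(benzyloxy)-2-bromo-4,6-bis(hydroxymethyl)phenol
Conditions: NaBH4 (2.5 equiv), THF–MeOH, 0 °C; pH 7 buffer
Reagents that add atoms: none
Why: Borohydride reduction of both aldehydes at 0 °C leaves aryl bromide and benzyl ethers alone, and the resulting hydroxymethyl phenol cannot condense with itself through ring carbon because the ring is fully substituted.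

Step 8
Reactants: 10 3,5-bis(benzyloxy)-2-bromo-4,6-bis(hydroxymethyl)phenol
Product: 15 3,5-bis(benzyloxy)-2,4-bis(hydroxymethyl)-6-(trimethylsilyl)phenyl trifluoromethanesulfonate, via tris(trimethylsilyl) ether 11 (not isolated), via aryllithium 12 (not isolated), via lithium 2-silylphenoxide 13 (not isolated), via bis(silyl ether) triflate 14 (not isolated)
Conditions: HMDS (3 equiv), THF, reflux, then evaporation; n-BuLi (1.1 equiv), THF, −78 °C; PhNTf2 (1.2 equiv), −78 °C to rt; AcOH–THF–H2O, rt
Reagents that add atoms: hexamethyldisilazane, C[Si](C)(C)N[Si](C)(C)C; N-phenylbis(trifluoromethanesulfonimide), O=S(=O)(C(F)(F)F)N(c1ccccc1)S(=O)(=O)C(F)(F)F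
Why: This is the standard retro-Brook route to 2-silylaryl triflates: after persilylation, bromine–lithium exchange at −78 °C outruns any deprotonation, silicon moves from the one flanking oxygen that bears it to the aryl carbanion (the other flanking oxygen is a benzyl ether), PhNTf2 triflates the freed phenoxide selectively, and dilute acetic acid removes only the two primary silyl ethers.

Step 9
Reactants: 15 3,5-bis(benzyloxy)-2,4-bis(hydroxymethyl)-6-(trimethylsilyl)phenyl trifluoromethanesulfonate; 5 1-[4,6-bis(benzyloxy)-2-methoxy-3-methylphenyl]butan-1-one (2.5 equiv)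
Product: 16 3,5-bis(benzyloxy)-2,4-bis{[2,6-bis(benzyloxy)-3-butanoyl-4-methoxy-5-methylphenyl]methyl}-6-(trimethylsilyl)phenyl trifluoromethanesulfonate
Conditions: Sc(OTf)3 (10 mol %), MeNO2–CH2Cl2, 0 °C to rt
Reagents that add atoms: none
Why: In this Lewis-acid-catalysed Friedel–Crafts benzylation each benzylic alcohol ionises to a cation stabilised by ortho and para benzyloxy groups and is captured by the only free ring carbon of 5, which lies between two benzyloxy groups and para to the methoxy group, while the aryl–silicon bond should survive because its ipso carbon sits in a hexasubstituted ring next to the electron-poor triflate, flanked by benzyloxy groups that are twisted out of conjugation.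

Step 10
Reactants: 16 3,5-bis(benzyloxy)-2,4-bis{[2,6-bis(benzyloxy)-3-butanoyl-4-methoxy-5-methylphenyl]methyl}-6-(trimethylsilyl)phenyl trifluoromethanesulfonate; 17 (2S)-2-methylbutanoic acid
Product: 21 (2S)-1-[2,4-bis(benzyloxy)-3,5-bis{[2,6-bis(benzyloxy)-3-butanoyl-4-methoxy-5-methylphenyl]methyl}-6-hydroxyphenyl]-2-methylbutan-1-one (agrimol B hexabenzyl ether), via caesium (2S)-2-methylbutanoate 18 (not isolated), via central-ring aryne 19 (not isolated), via aryl caesium ester adduct 20 (not isolated)
Conditions: 17 (3 equiv), Cs2CO3 (0.5 equiv per acid), MeOH, rt, then evaporation and toluene azeotrope; 16, CsF (3 equiv), 18-crown-6 (1 equiv), THF–toluene, 65 °C; then 0.5 M aq. HCl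
Reagents that add atoms: none
Why: Fluoride attacks silicon of 16, triflate leaves and aryne 19 forms across the former silyl- and triflate-bearing carbons; the oxygen of dry carboxylate 18 adds to the aryne carbon next to the CH2–aryl arm to give 20, whose carbanion, placed beside the benzyloxy group, attacks the carbonyl of the adjacent ester in a four-centre 1,3-shift of the acyl group from oxygen to carbon that ends as the chelated caesium phenoxide of 21. The closest known reaction type is the fluoride-mediated formal insertion of arynes into the C–O bond of carboxylic acids to give ortho-hydroxyaryl ketones, an aryne-triggered anionic Fries-type shift. No ring is closed, the step forming one aryl C–O and one aryl C–C bond on the existing central ring. No new stereocentre arises, and the (S) centre carried in by 17 is kept because its alpha C–H bond is not touched in either the addition or the acyl shift and the medium holds no strong base. The step needs regioselectivity in the first addition, which the benzyloxy oxygen beside one aryne carbon should secure by making the distal carbon the electrophilic one and by stabilising the carbanion left next to itself. It also needs the acyl shift to outrun protonation to the simple aryl ester, which the pre-formed, dried caesium salt in an aprotic solvent should secure.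

Step 11
Reactants: 21 agrimol B hexabenzyl ether
Product: 22 agrimol B, (2S)-1-{3,5-bis[(3-butanoyl-2,6-dihydroxy-4-methoxy-5-methylphenyl)methyl]-2,4,6-trihydroxyphenyl}-2-methylbutan-1-one
Conditions: H2 (1 atm), 10% Pd/C, EtOAc–MeOH, rt
Reagents that add atoms: none
Why: Catalytic hydrogenolysis cleaves the six aryl benzyl ethers under neutral conditions, which spare the diarylmethane bridges, the hindered hydrogen-bonded aryl ketones, the methyl ethers and the stereocentre alpha to the ketone.

**Compound list**

1 | 2-methylbenzene-1,3,5-triol | Cc1c(O)cc(O)cc1O | starting material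
2 | butanoyl chloride | CCCC(=O)Cl | starting material
3 | 1-(2,4,6-trihydroxy-3-methylphenyl)butan-1-one | CCCC(=O)c1c(O)c(C)c(O)cc1O | intermediate
4 | 1-[4,6-bis(benzyloxy)-2-hydroxy-3-methylphenyl]butan-1-one | CCCC(=O)c1c(O)c(C)c(OCc2ccccc2)cc1OCc1ccccc1 | intermediate
5 | 1-[4,6-bis(benzyloxy)-2-methoxy-3-methylphenyl]butan-1-one | CCCC(=O)c1c(OC)c(C)c(OCc2ccccc2)cc1OCc1ccccc1 | intermediate
6 | 2,4,6-trihydroxybenzaldehyde | O=Cc1c(O)cc(O)cc1O | starting material
7 | 2,4-bis(benzyloxy)-6-hydroxybenzaldehyde | O=Cc1c(O)cc(OCc2ccccc2)cc1OCc1ccccc1 | intermediate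
8 | 4,6-bis(benzyloxy)-3-bromo-2-hydroxybenzaldehyde | O=Cc1c(O)c(Br)c(OCc2ccccc2)cc1OCc1ccccc1 | intermediate
9 | 2,4-bis(benzyloxy)-5-bromo-6-hydroxybenzene-1,3-dicarbaldehyde | O=Cc1c(O)c(Br)c(OCc2ccccc2)c(C=O)c1OCc1ccccc1 | intermediate
10 | 3,5-bis(benzyloxy)-2-bromo-4,6-bis(hydroxymethyl)phenol | OCc1c(O)c(Br)c(OCc2ccccc2)c(CO)c1OCc1ccccc1 | intermediate
11 | tris(trimethylsilyl) ether of 10 | C[Si](C)(C)OCc1c(O[Si](C)(C)C)c(Br)c(OCc2ccccc2)c(CO[Si](C)(C)C)c1OCc1ccccc1 | intermediate
12 | aryllithium from 11 (lithium in place of bromine) | C[Si](C)(C)OCc1c(O[Si](C)(C)C)c([Li])c(OCc2ccccc2)c(CO[Si](C)(C)C)c1OCc1ccccc1 | intermediate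
13 | lithium 3,5-bis(benzyloxy)-2,4-bis(trimethylsilyloxymethyl)-6-(trimethylsilyl)phenoxide | [Li+].C[Si](C)(C)OCc1c([O-])c([Si](C)(C)C)c(OCc2ccccc2)c(CO[Si](C)(C)C)c1OCc1ccccc1 | intermediate
14 | 3,5-bis(benzyloxy)-2,4-bis(trimethylsilyloxymethyl)-6-(trimethylsilyl)phenyl trifluoromethanesulfonate | C[Si](C)(C)OCc1c(OS(=O)(=O)C(F)(F)F)c([Si](C)(C)C)c(OCc2ccccc2)c(CO[Si](C)(C)C)c1OCc1ccccc1 | intermediate
15 | 3,5-bis(benzyloxy)-2,4-bis(hydroxymethyl)-6-(trimethylsilyl)phenyl trifluoromethanesulfonate | OCc1c(OS(=O)(=O)C(F)(F)F)c([Si](C)(C)C)c(OCc2ccccc2)c(CO)c1OCc1ccccc1 | intermediate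
16 | 3,5-bis(benzyloxy)-2,4-bis{[2,6-bis(benzyloxy)-3-butanoyl-4-methoxy-5-methylphenyl]methyl}-6-(trimethylsilyl)phenyl trifluoromethanesulfonate | C[Si](C)(C)c1c(OS(=O)(=O)C(F)(F)F)c(Cc2c(OCc3ccccc3)c(C)c(OC)c(C(=O)CCC)c2OCc2ccccc2)c(OCc2ccccc2)c(Cc2c(OCc3ccccc3)c(C)c(OC)c(C(=O)CCC)c2OCc2ccccc2)c1OCc1ccccc1 | intermediate
17 | (2S)-2-methylbutanoic acid | CC[C@H](C)C(=O)O | starting material
18 | caesium (2S)-2-methylbutanoate | CC[C@H](C)C(=O)[O-].[Cs+] | intermediate
19 | 3,5-bis(benzyloxy)-4,6-bis{[2,6-bis(benzyloxy)-3-butanoyl-4-methoxy-5-methylphenyl]methyl}-1,2-didehydrobenzene (central-ring aryne) | C1#CC(Cc2c(OCc3ccccc3)c(C)c(OC)c(C(=O)CCC)c2OCc2ccccc2)=C(OCc2ccccc2)C(Cc2c(OCc3ccccc3)c(C)c(OC)c(C(=O)CCC)c2OCc2ccccc2)=C1OCc1ccccc1 | intermediate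
20 | {2,4-bis(benzyloxy)-3,5-bis{[2,6-bis(benzyloxy)-3-butanoyl-4-methoxy-5-methylphenyl]methyl}-6-[(2S)-2-methylbutanoyloxy]phenyl}caesium | CC[C@H](C)C(=O)Oc1c([Cs])c(OCc2ccccc2)c(Cc2c(OCc3ccccc3)c(C)c(OC)c(C(=O)CCC)c2OCc2ccccc2)c(OCc2ccccc2)c1Cc1c(OCc2ccccc2)c(C)c(OC)c(C(=O)CCC)c1OCc1ccccc1 | intermediate
21 | (2S)-1-[2,4-bis(benzyloxy)-3,5-bis{[2,6-bis(benzyloxy)-3-butanoyl-4-methoxy-5-methylphenyl]methyl}-6-hydroxyphenyl]-2-methylbutan-1-one | O=C([C@@H](C)CC)c1c(O)c(Cc2c(OCc3ccccc3)c(C)c(OC)c(C(=O)CCC)c2OCc2ccccc2)c(OCc2ccccc2)c(Cc2c(OCc3ccccc3)c(C)c(OC)c(C(=O)CCC)c2OCc2ccccc2)c1OCc1ccccc1 | intermediate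
22 | agrimol B, (2S)-1-{3,5-bis[(3-butanoyl-2,6-dihydroxy-4-methoxy-5-methylphenyl)methyl]-2,4,6-trihydroxyphenyl}-2-methylbutan-1-one | CCCC(=O)c1c(O)c(Cc2c(O)c(Cc3c(O)c(C)c(OC)c(C(=O)CCC)c3O)c(O)c(C(=O)[C@@H](C)CC)c2O)c(O)c(C)c1OC | target

**Step count and risks**

Total step count: 11. Longest linear sequence: 8 steps (6 to 22, steps 4 to 11).

Steps most likely to fail:

1. Step 10. The aryl anion may be protonated before it reaches the ester carbonyl, the hindered aryne may be captured by a neighbouring benzyloxy oxygen instead of the carboxylate, or fluoride may erode the configuration by enolisation next to the new ketone. The fallback splits the insertion into two known operations and sets out from 16. Fluoride-induced O-arylation of the free acid 17 (CsF, MeCN, rt), in which the acid proton quenches the aryl anion, should give 3,5-bis(benzyloxy)-2,4-bis{[2,6-bis(benzyloxy)-3-butanoyl-4-methoxy-5-methylphenyl]methyl}phenyl (2S)-2-methylbutanoate F1. A Fries rearrangement (Sc(OTf)3 cat., toluene–MeNO2, 80 °C) should then move the acyl group to the only free ring position, which is ortho to the ester oxygen, and the route is rejoined at 21. The enantiomeric purity would have to be checked after the Lewis acid step.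

2. Step 9. Acid released during the alkylation may cleave the aryl–silicon bond by ipso protonation, the second and more hindered alkylation may stall, or benzyl groups may migrate. The fallback replaces the cationic coupling by a Suzuki–Miyaura coupling and sets out from 15 and 5. An Appel reaction (CBr4, PPh3, CH2Cl2, 0 °C) on 15 should give 3,5-bis(benzyloxy)-2,4-bis(bromomethyl)-6-(trimethylsilyl)phenyl trifluoromethanesulfonate F2. Bromination of 5 at its only ring CH (NBS, MeCN) should give 1-[2,4-bis(benzyloxy)-3-bromo-6-methoxy-5-methylphenyl]butan-1-one F3, and Miyaura borylation (B2pin2, Pd(dppf)Cl2, KOAc, dioxane, 90 °C) should turn it into 1-[2,4-bis(benzyloxy)-6-methoxy-5-methyl-3-(4,4,5,5-tetramethyl-1,3,2-dioxaborolan-2-yl)phenyl]butan-1-one F4. Coupling of F2 with two equivalents of F4 (Pd(PPh3)4, K3PO4, toluene–H2O, 70 °C) should give 16, since the benzylic C–Br bonds add to palladium far faster than the hindered ortho-silylated aryl triflate.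

3. Step 6. The ring already carries a formyl group and a bromine, so formylation may be slow, and forcing it may chlorinate the ring or cost a benzyl group. The fallback brings in the second one-carbon arm through the phenoxide instead of the neutral phenol and sets out from 8. Hydroxymethylation with aqueous formaldehyde and NaOH at 0 °C to rt (Lederer–Manasse reaction) should occur at the only open ring position, para to the phenoxide oxygen, and give 4,6-bis(benzyloxy)-3-bromo-2-hydroxy-5-(hydroxymethyl)benzaldehyde F5. Reduction of its remaining aldehyde with NaBH4 (THF–MeOH, 0 °C) rejoins the route at 10.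

Further compounds
F1 | step 10 | 3,5-bis(benzyloxy)-2,4-bis{[2,6-bis(benzyloxy)-3-butanoyl-4-methoxy-5-methylphenyl]methyl}phenyl (2S)-2-methylbutanoate | CC[C@H](C)C(=O)Oc1cc(OCc2ccccc2)c(Cc2c(OCc3ccccc3)c(C)c(OC)c(C(=O)CCC)c2OCc2ccccc2)c(OCc2ccccc2)c1Cc1c(OCc2ccccc2)c(C)c(OC)c(C(=O)CCC)c1OCc1ccccc1
F2 | step 9 | 3,5-bis(benzyloxy)-2,4-bis(bromomethyl)-6-(trimethylsilyl)phenyl trifluoromethanesulfonate | BrCc1c(OS(=O)(=O)C(F)(F)F)c([Si](C)(C)C)c(OCc2ccccc2)c(CBr)c1OCc1ccccc1
F3 | step 9 | 1-[2,4-bis(benzyloxy)-3-bromo-6-methoxy-5-methylphenyl]butan-1-one | CCCC(=O)c1c(OC)c(C)c(OCc2ccccc2)c(Br)c1OCc1ccccc1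
F4 | step 9 | 1-[2,4-bis(benzyloxy)-6-methoxy-5-methyl-3-(4,4,5,5-tetramethyl-1,3,2-dioxaborolan-2-yl)phenyl]butan-1-one | CCCC(=O)c1c(OC)c(C)c(OCc2ccccc2)c(B2OC(C)(C)C(C)(C)O2)c1OCc1ccccc1
F5 | step 6 | 4,6-bis(benzyloxy)-3-bromo-2-hydroxy-5-(hydroxymethyl)benzaldehyde | O=Cc1c(O)c(Br)c(OCc2ccccc2)c(CO)c1OCc1ccccc1
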